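**Retrosynthetic overview**
1. Target 14 ⇒ acyclic bis-diene 11 + two oxalyl chloride 12. A two-directional [4+2] C,C-diacylation closes ring A (methoxy-hydroxy-quinone) and ring B (dihydroxy-quinone) together in the last step; no ring exists before it.
2. Enabling feature: in each ring the two adjacent oxygen-bearing carbons on one side (ring A: the C=O next to C–CH3 and the C–OH next to the chain-bearing carbon) form an oxalyl C2 unit. The other four ring carbons (C–CH3, C–O, C–O, C–chain) form a 2,3-dioxygenated buta-1,3-diene, and two enol ethers plus two acyl groups add up exactly to the quinone oxidation level.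
3. 11 ⇒ enone 10 (silyl enol ether formation) ⇒ ester 6 + phosphonate 7 + acetaldehyde 9 (acylation, then Horner–Wadsworth–Emmons). This fixes OCH3 on the diene carbon next to the CH3-bearing terminus of ring A.
4. The ring B diene in 6 ⇒ 1,2-diketone 5 ⇒ alkyne 4 ⇒ 16-bromohexadecanoic acid 1 + but-1-yne 2. The C16 acid supplies the 13 methylenes and three ring carbons.

Key step: step 8

Remark: the enol-ether and silyl-enol-ether double bonds of 6, 8, 10 and 11 should form as E/Z mixtures whose geometry is erased in step 8, so they are drawn without alkene descriptors; 8 is racemic at one centre that step 6 removes; the target has no stereocentre.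

**Step 1**
Reactants: 1 16-bromohexadecanoic acid; 2 but-1-yne
Product: 3 icos-17-ynoic acid
Conditions: 2 (3.5 equiv), n-BuLi (3.1 equiv), THF/DMPU, −78 °C → rt; then 1 M HCl
Reagents that add atoms: none
Why: Acetylide alkylation (SN2 of the lithium acetylide on the primary bromide), with the acid carried in the flask as its lithium carboxylate so that no protecting group is needed.

**Step 2**
Reactants: 3 icos-17-ynoic acid
Product: 4 methyl icos-17-ynoate
Conditions: MeOH, cat. H2SO4, reflux
Reagents that add atoms: methanol, CO
Why: Fischer esterification, to which the internal alkyne is inert.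

**Step 3**
Reactants: 4 methyl icos-17-ynoate
Product: 5 methyl 17,18-dioxoicosanoate
Conditions: RuCl3·xH2O (2 mol %), NaIO4 (3 equiv), NaHCO3, MgSO4, EtOAc/MeCN/H2O, 0 °C, short contact
Reagents that add atoms: sodium periodate, [Na+].[O-]I(=O)(=O)=O
Why: Ruthenium tetroxide alkyne oxidation (RuO4 formed in the flask) should convert the internal alkyne into the 1,2-diketone while the saturated chain and the ester stay untouched under buffered conditions.

**Step 4**
Reactants: 5 methyl 17,18-dioxoicosanoate
Product: 6 methyl 17,18-bis[(tert-butyldimethylsilyl)oxy]icosa-16,18-dienoate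
Conditions: TBSOTf (2.3 equiv), Et3N (3 equiv), CH2Cl2, 0 °C
Reagents that add atoms: tert-butyldimethylsilyl trifluoromethanesulfonate, CC(C)(C)[Si](C)(C)OS(=O)(=O)C(F)(F)F
Why: Soft enolisation (silyl triflate/amine silyl enol ether formation) in which each ketone can only enolise toward its single α-methylene, giving a 2,3-bis(silyloxy)-1,3-diene that hides the base-sensitive diketone from steps 5 and 6 and is already the ring B bis-nucleophile, the ester being silylated far more slowly.

**Step 5**
Reactants: 6 bis-silyl dienyl ester; 7 diethyl (methoxymethyl)phosphonate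
Product: 8 diethyl {18,19-bis[(tert-butyldimethylsilyl)oxy]-1-methoxy-2-oxohenicosa-17,19-dien-1-yl}phosphonate (racemic)
Conditions: 7 (2.3 equiv), LiN(i-Pr)2 (2.3 equiv), THF, −78 °C; then 6, −78 → −40 °C; aq. NH4Cl
Reagents that add atoms: none
Why: Claisen-type acylation of the α-lithiated phosphonate by the methyl ester should give the β-ketophosphonate (the second equivalent of carbanion is consumed by the acidic product), TBS enol ethers being inert to stabilised carbanions at −78 °C and the new stereocentre being racemic and removed in step 6.

**Step 6**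
Reactants: 8 β-ketophosphonate; 9 acetaldehyde
Product: 10 20,21-bis[(tert-butyldimethylsilyl)oxy]-3-methoxytricosa-2,19,21-trien-4-one
Conditions: NaH (1.05 equiv), THF, 0 °C; then 9 (3 equiv), −20 °C → rt
Reagents that add atoms: none
Why: Horner–Wadsworth–Emmons olefination, which places the methoxy group on the enone α-carbon, that is on the future ring carbon next to C–CH3, the E/Z outcome being irrelevant.

**Step 7**
Reactants: 10 methoxy enone
Product: 11 4,20,21-tris[(tert-butyldimethylsilyl)oxy]-3-methoxytricosa-2,4,19,21-tetraene
Conditions: TBSOTf (1.3 equiv), Et3N (2 equiv), Et2O, −78 → 0 °C; pentane, filtration under argon, used crude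
Reagents that add atoms: tert-butyldimethylsilyl trifluoromethanesulfonate, CC(C)(C)[Si](C)(C)OS(=O)(=O)C(F)(F)F
Why: Silyl triflate/amine soft enolisation of the enone, in which deprotonation of the O-silylated ketone at the adjacent α'-methylene is the kinetically preferred path and should give the cross-conjugated 2-methoxy-3-silyloxy-1,3-diene while the existing bis-silyl diene is unchanged.

**Step 8**
Reactants: 11 tris-silyl bis-diene; 12 oxalyl chloride
Product: 14 the target bis-quinone, via tris-TBS bis(ortho-quinone) 13 (not isolated)
Conditions: 12 (2.3 equiv), 2,6-di-tert-butyl-4-methylpyridine (4.6 equiv), CH2Cl2 (0.01 M), −78 °C → rt; then 0.5 M HCl/THF, 0 °C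
Reagents that add atoms: none
Why: Proposed new method: each 2,3-dioxygenated 1,3-diene should act as a 1,4-C,C-bis-nucleophile toward oxalyl chloride: one enol-ether terminus attacks an acid chloride carbon and loses a proton to the hindered pyridine (addition–elimination that regenerates the enol ether), then the other terminus attacks the tethered α-keto acid chloride, so that the C(CH3)–C(=O) and C(chain)–C(OH) bonds of ring A and the corresponding two bonds of ring B all arise from two oxalyl units in one operation, after which aqueous acid cleaves the O–Si bonds and the 4-hydroxy-1,2-quinones tautomerise to the 2-hydroxy-1,4-quinones. The closest known reaction types are the uncatalysed β-C-acylation of enol ethers by oxalyl chloride and the double Friedel–Crafts acylation of 2,2'-linked electron-rich biaryls by oxalyl chloride to phenanthrene-9,10-quinones. Rings A and B are each closed by a 6-(enolendo)-exo-trig acyl substitution, and no stereocentre is formed. The step needs C- over O-acylation (an enol freed by early desilylation could close to a five-membered furan-2,3-dione), which the TBS groups and the non-nucleophilic base should secure by keeping silicon or methyl on every diene oxygen until both C–C bonds exist, and it needs ring closure over chain growth, which the six-membered transition state and the dilution should secure. The OCH3/OH pattern of ring A cannot scramble, because the methyl ether sits on the diene carbon next to the CH3-bearing terminus whereas the silylated oxygen ends as a quinone carbonyl. No oxidant is needed, since two enol ethers plus two acyl groups already equal the quinone oxidation level.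

**Compound list**
1 | 16-bromohexadecanoic acid | OC(=O)CCCCCCCCCCCCCCCBr | starting material
2 | but-1-yne | CCC#C | starting material
3 | icos-17-ynoic acid | CCC#CCCCCCCCCCCCCCCCC(=O)O | intermediate
4 | methyl icos-17-ynoate | CCC#CCCCCCCCCCCCCCCCC(=O)OC | intermediate
5 | methyl 17,18-dioxoicosanoate | CCC(=O)C(=O)CCCCCCCCCCCCCCCC(=O)OC | intermediate
6 | methyl 17,18-bis[(tert-butyldimethylsilyl)oxy]icosa-16,18-dienoate (mixture of alkene isomers) | CC=C(O[Si](C)(C)C(C)(C)C)C(O[Si](C)(C)C(C)(C)C)=CCCCCCCCCCCCCCCC(=O)OC | intermediate
7 | diethyl (methoxymethyl)phosphonate | CCOP(=O)(COC)OCC | starting material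
8 | diethyl {18,19-bis[(tert-butyldimethylsilyl)oxy]-1-methoxy-2-oxohenicosa-17,19-dien-1-yl}phosphonate (racemic, mixture of alkene isomers) | CCOP(=O)(OCC)C(OC)C(=O)CCCCCCCCCCCCCCC=C(O[Si](C)(C)C(C)(C)C)C(O[Si](C)(C)C(C)(C)C)=CC | intermediate
9 | acetaldehyde | CC=O | starting material
10 | 20,21-bis[(tert-butyldimethylsilyl)oxy]-3-methoxytricosa-2,19,21-trien-4-one (mixture of alkene isomers) | CC=C(OC)C(=O)CCCCCCCCCCCCCCC=C(O[Si](C)(C)C(C)(C)C)C(O[Si](C)(C)C(C)(C)C)=CC | intermediate
11 | 4,20,21-tris[(tert-butyldimethylsilyl)oxy]-3-methoxytricosa-2,4,19,21-tetraene (mixture of alkene isomers) | CC=C(OC)C(O[Si](C)(C)C(C)(C)C)=CCCCCCCCCCCCCCC=C(O[Si](C)(C)C(C)(C)C)C(O[Si](C)(C)C(C)(C)C)=CC | intermediate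
12 | oxalyl chloride | O=C(Cl)C(Cl)=O | starting material
13 | 4,5-bis[(tert-butyldimethylsilyl)oxy]-3-{13-[2-(tert-butyldimethylsilyl)oxy-3-methoxy-4-methyl-5,6-dioxocyclohexa-1,3-dien-1-yl]tridecyl}-6-methylcyclohexa-3,5-diene-1,2-dione | COC1=C(C)C(=O)C(=O)C(CCCCCCCCCCCCCC2=C(O[Si](C)(C)C(C)(C)C)C(O[Si](C)(C)C(C)(C)C)=C(C)C(=O)C2=O)=C1O[Si](C)(C)C(C)(C)C | intermediate
14 | 3-[13-(2,5-dihydroxy-4-methyl-3,6-dioxocyclohexa-1,4-dien-1-yl)tridecyl]-2-hydroxy-5-methoxy-6-methylcyclohexa-2,5-diene-1,4-dione (CNP0107579.0) | COC1=C(C)C(=O)C(O)=C(CCCCCCCCCCCCCC2=C(O)C(=O)C(C)=C(O)C2=O)C1=O | target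

**Totals**
Total step count: 8. Longest linear sequence: 8 steps (1 → 14).

**Steps most likely to fail**

Step 8 (proposed new method). After the first acylation the ring may close through oxygen instead of carbon, chains may grow between molecules, or the dienes may be protodesilylated before they are acylated. The fallback leaves the route at 10 and returns at 14. Aqueous HCl in THF should hydrolyse the three enol ethers of 10 to tricosane-3,4,20,21-tetraone F1. F1 would then be condensed at both ends with diethyl oxalate under alkoxide (KOt-Bu, THF/t-BuOH, then H3O+). This is the oxalate double Claisen annulation (Claisen, then Dieckmann-type closure) known from the synthesis of cyclopentane-1,2,4-triones from dialkyl ketones, here closing six-membered rings, and it should give 3,3'-(tridecane-1,13-diyl)bis(2,5-dihydroxy-6-methylcyclohexa-2,5-diene-1,4-dione) F2. Partial acid-catalysed O-methylation of F2 (MeOH, cat. H2SO4, stopped at low conversion) should then give 14 beside its regioisomer and more highly methylated material. 14 would be separated by preparative HPLC and unreacted F2 recycled. This fallback gives up the built-in control of mono-methylation and of the methoxy position.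

Step 5. The α-alkoxy carbanion may transfer a proton to the ester instead of adding to it, or the silyl dienol ether may be lost on work-up and chromatography. The fallback leaves the route at 4 and returns at 11, and carries no silyl enol ether through carbanion chemistry. Ester 4 would be acylated with lithiated 7 to give diethyl (1-methoxy-2-oxohenicos-18-yn-1-yl)phosphonate F3. RuCl3/NaIO4 oxidation of the alkyne should give diethyl (1-methoxy-2,18,19-trioxohenicosyl)phosphonate F4. Horner–Wadsworth–Emmons olefination with acetaldehyde under LiCl/i-Pr2NEt in MeCN, which should deprotonate only the chelated ketophosphonate, would give 3-methoxytricos-2-ene-4,20,21-trione F5. One global silylation (TBSOTf 3.5 equiv, Et3N, Et2O) should convert the diketone and the enone of F5 into 11.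

Step 3. Over-oxidation may cleave the C–C bond of the newly formed diketone to carboxylic acids. The fallback leaves the route at 4 and returns at 5, and builds the diketone stepwise. Semi-hydrogenation (H2, Pd/CaCO3–Pb(OAc)2, quinoline) should give methyl (Z)-icos-17-enoate F6. Syn-dihydroxylation (cat. OsO4, NMO) should give racemic methyl (17R*,18S*)-17,18-dihydroxyicosanoate F7. Double Swern oxidation (DMSO, (CF3CO)2O, Et3N, −78 °C) would oxidise both carbinols without C–C cleavage and give 5.

**Further compounds**
F1 | step 8 | tricosane-3,4,20,21-tetraone | CCC(=O)C(=O)CCCCCCCCCCCCCCCC(=O)C(=O)CC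
F2 | step 8 | 3,3'-(tridecane-1,13-diyl)bis(2,5-dihydroxy-6-methylcyclohexa-2,5-diene-1,4-dione) | CC1=C(O)C(=O)C(CCCCCCCCCCCCCC2=C(O)C(=O)C(C)=C(O)C2=O)=C(O)C1=O
F3 | step 5 | diethyl (1-methoxy-2-oxohenicos-18-yn-1-yl)phosphonate (racemic) | CCOP(=O)(OCC)C(OC)C(=O)CCCCCCCCCCCCCCCC#CCC
F4 | step 5 | diethyl (1-methoxy-2,18,19-trioxohenicosyl)phosphonate (racemic) | CCOP(=O)(OCC)C(OC)C(=O)CCCCCCCCCCCCCCCC(=O)C(=O)CC
F5 | step 5 | 3-methoxytricos-2-ene-4,20,21-trione (mixture of alkene isomers) | CC=C(OC)C(=O)CCCCCCCCCCCCCCCC(=O)C(=O)CC
F6 | step 3 | methyl (Z)-icos-17-enoate | CC/C=C\CCCCCCCCCCCCCCCC(=O)OC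
F7 | step 3 | methyl (17R*,18S*)-17,18-dihydroxyicosanoate (racemic) | CC[C@@H](O)[C@@H](O)CCCCCCCCCCCCCCCC(=O)OC
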